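**Retrosynthetic overview**
1. Octacosanolide is a 29-membered oxacycle: lactone carbonyl C1, methylenes C2–C28, ring O. The C14–C15 bond in the middle of the (CH2)27 chain is cut and each carbon is given a carboxyl group, which leads to the open-chain diacid 6, HO2C–(CH2)13–C(=O)O–(CH2)14–CO2H. In the forward sense a ring-closing Kolbe coupling (anodic double decarboxylation) forms this bond in the last step.
2. Diacid 6 is cut at the acyl C1–O bond (Steglich esterification) into monobenzyl pentadecanedioate 4 and benzyl 15-hydroxypentadecanoate 2. Both benzyl esters are removed in one hydrogenolysis; 2 and 4 come from the commercial C15 acids 1 and 3.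
3. Enabling feature: the ring carries one functional group only, the ester C1(=O)–O–C28. C14 and C15 are plain ring CH2 groups, separated from it by 12 and 13 methylenes, so each can carry a CO2H that leaves as CO2 and gives a primary, non-stabilised alkyl radical, the type that Kolbe coupling joins best. The O–C28 ester link is the tether between the two C15 halves.
4. Ring order: there is one ring, and it is formed in step 5.

Key step: step 5

Remark: the target has no stereocentre and no stereogenic double bond; it is achiral, so no step has to control configuration.

**Route**

Step 1
Reactants: 1 15-hydroxypentadecanoic acid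
Product: 2 benzyl 15-hydroxypentadecanoate
Conditions: BnBr, KHCO3, DMF, rt → 40 °C
Reagents that add atoms: benzyl bromide, BrCc1ccccc1
Why: Bicarbonate deprotonates only the carboxylic acid, and the carboxylate is benzylated by SN2 O-alkylation while the primary alcohol should stay free.

Step 2
Reactants: 3 pentadecanedioic acid
Product: 4 15-(benzyloxy)-15-oxopentadecanoic acid (monobenzyl pentadecanedioate)
Conditions: BnBr (limiting), KHCO3, DMF, 40 °C; 3 in excess and recovered
Reagents that add atoms: benzyl bromide, BrCc1ccccc1
Why: The same carboxylate SN2 benzylation serves as a statistical desymmetrisation of the symmetric diacid; an excess of 3 should keep the dibenzyl ester minor, and diacid, monoester and diester differ enough in polarity to be separated.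

Step 3
Reactants: 2 benzyl 15-hydroxypentadecanoate; 4 15-(benzyloxy)-15-oxopentadecanoic acid
Product: 5 benzyl 15-{[15-(benzyloxy)-15-oxopentadecanoyl]oxy}pentadecanoate
Conditions: DCC, DMAP (cat.), CH2Cl2, 0 °C → rt
Reagents that add atoms: none
Why: Steglich esterification (carbodiimide activation, DMAP acyl transfer) should join the only free acid to the only free primary alcohol, the two benzyl esters being inert.

Step 4
Reactants: 5 benzyl 15-{[15-(benzyloxy)-15-oxopentadecanoyl]oxy}pentadecanoate
Product: 6 15-[(14-carboxytetradecanoyl)oxy]pentadecanoic acid
Conditions: H2 (1 atm), Pd/C, THF–EtOAc, rt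
Reagents that add atoms: none
Why: Catalytic hydrogenolysis cleaves both benzylic C–O bonds under neutral conditions, whereas the internal alkyl ester has no benzylic C–O bond and should survive.

Step 5
Reactants: 6 15-[(14-carboxytetradecanoyl)oxy]pentadecanoic acid
Product: 8 octacosanolide (oxacyclononacosan-2-one), via alkyl biradical 7 (not isolated)
Conditions: undivided cell, Pt anode (small area, high current density)/Pt cathode, constant current, Et3N (10 mol %), MeOH–pyridine 4:1, 45 °C, 6 added slowly by syringe pump (pseudo-high dilution)
Reagents that add atoms: none
Why: Proposed new method: at a platinum anode above the Kolbe potential both carboxylates of the partly neutralised diacid, held in the anodic double layer by their charge, should be oxidised in quick succession to acyloxy radicals that lose CO2 at once, leaving the primary C14 and C15 radicals of biradical 7, which collapses by radical–radical combination to the C14–C15 bond. The closest known reaction types are the intermolecular Kolbe dimerisation of long-chain alkanoates and diacid half-esters, which makes exactly this kind of CH2–CH2 bond, and the collapse of long-chain α,ω-alkyl biradicals to large rings after extrusion of CO2 or CO; a ring-closing Kolbe coupling of this size has no close precedent. The 29-membered ring is closed by end-to-end combination of the two termini of a 1,29-biradical (no exo/endo question, since no π bond is attacked), and a ring of this size should be strain-free, so that only an entropic price is paid. No stereocentre is formed. The step needs (i) intramolecular over intermolecular coupling, to be secured by feeding 6 slowly so that few substrate radicals share the anode surface while a small anode at high current density oxidises the second carboxylate within the lifetime of the first radical, and (ii) radical coupling over further oxidation to cations (Hofer–Moest products), secured in the substrate by both radical sites being primary, unbranched, free of α- or β-heteroatoms and 12 or more CH2 groups away from the ester. The ester is not oxidised at the anode, and with an amine as the only base no alkoxide should be present to cleave it or the product lactone.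

**Compound list**
1 | 15-hydroxypentadecanoic acid | OCCCCCCCCCCCCCCC(=O)O | starting material
2 | benzyl 15-hydroxypentadecanoate | OCCCCCCCCCCCCCCC(=O)OCc1ccccc1 | intermediate
3 | pentadecanedioic acid | OC(=O)CCCCCCCCCCCCCC(=O)O | starting material
4 | 15-(benzyloxy)-15-oxopentadecanoic acid | OC(=O)CCCCCCCCCCCCCC(=O)OCc1ccccc1 | intermediate
5 | benzyl 15-{[15-(benzyloxy)-15-oxopentadecanoyl]oxy}pentadecanoate | O=C(OCc1ccccc1)CCCCCCCCCCCCCC(=O)OCCCCCCCCCCCCCCC(=O)OCc1ccccc1 | intermediate
6 | 15-[(14-carboxytetradecanoyl)oxy]pentadecanoic acid | OC(=O)CCCCCCCCCCCCCC(=O)OCCCCCCCCCCCCCCC(=O)O | intermediate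
7 | alkyl biradical (radical centres at the two chain ends, the future C14 and C15) | [CH2]CCCCCCCCCCCCC(=O)OCCCCCCCCCCCCC[CH2] | intermediate (not isolated)
8 | octacosanolide (oxacyclononacosan-2-one) | O=C1CCCCCCCCCCCCCCCCCCCCCCCCCCCO1 | target

**Step count**
Total step count: 5
Longest linear sequence: 4 steps (steps 1, 3, 4, 5, or equally steps 2, 3, 4, 5)

**Steps most likely to fail**

1. Step 5. Radical–radical coupling between neighbouring molecules on the anode may outrun ring closure and give oligomers, accompanied by disproportionation of the radical ends and over-oxidation to cations. The fallback uses known chemistry, closes the same bond as an alkene, sets out from 1 and returns to the route at 8. Compound 1 would be converted with 48 % aq. HBr and H2SO4 at reflux into 15-bromopentadecanoic acid F1. E2 elimination with t-BuOK in THF, the acid being masked as its carboxylate, would give pentadec-14-enoic acid F2. Part of F2 would be reduced with LiAlH4 in THF to pentadec-14-en-1-ol F3. Steglich esterification (DCC, DMAP) of F2 with F3 would give pentadec-14-en-1-yl pentadec-14-enoate F4. Ring-closing olefin metathesis (second-generation Ru–NHC benzylidene catalyst, CH2Cl2, reflux, high dilution) would close the C14=C15 bond with loss of ethylene and give oxacyclononacos-15-en-2-one F5 as an E/Z mixture. Hydrogenation of F5 (H2, Pd/C, EtOAc) would then give 8.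

2. Step 2. Over-alkylation to the dibenzyl ester and incomplete conversion may leave three homologous species that are tedious to separate. The fallback desymmetrises with an excess of a bis-electrophile instead of a statistical protection; it sets out from 3 (and uses 2 from step 1) and returns to the route at 6, so that compounds 4 and 5 are bypassed. Compound 3 would be converted with SOCl2 into pentadecanedioyl dichloride F6. Slow addition of 2 to a large excess of F6 (pyridine, CH2Cl2, 0 °C) would give benzyl 15-[(15-chloro-15-oxopentadecanoyl)oxy]pentadecanoate F7, which is not isolated. Aqueous hydrolysis would give 15-{[15-(benzyloxy)-15-oxopentadecyl]oxy}-15-oxopentadecanoic acid F8, the excess of F6 returning to 3. Hydrogenolysis of the single benzyl ester of F8 (H2, Pd/C) would give 6.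

3. Step 3. O→N acyl migration in the activated acid to an unreactive N-acylurea, and sluggish coupling of two waxy long-chain partners, may leave the esterification incomplete. The fallback makes the ester by alkylation at O–C28 instead of acylation; it sets out from 2 and returns to the route at 5. Compound 2 would be converted with MsCl and Et3N in CH2Cl2 into benzyl 15-[(methylsulfonyl)oxy]pentadecanoate F9. The caesium carboxylate of 4 (Cs2CO3, DMF, 60 °C) would displace the mesylate by SN2 and give 5.

**Further compounds**
F1 | step 5 | 15-bromopentadecanoic acid | OC(=O)CCCCCCCCCCCCCCBr
F2 | step 5 | pentadec-14-enoic acid | OC(=O)CCCCCCCCCCCCC=C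
F3 | step 5 | pentadec-14-en-1-ol | OCCCCCCCCCCCCCC=C
F4 | step 5 | pentadec-14-en-1-yl pentadec-14-enoate | C=CCCCCCCCCCCCCC(=O)OCCCCCCCCCCCCCC=C
F5 | step 5 | oxacyclononacos-15-en-2-one (E/Z mixture) | O=C1CCCCCCCCCCCCC=CCCCCCCCCCCCCCO1
F6 | step 2 | pentadecanedioyl dichloride | ClC(=O)CCCCCCCCCCCCCC(=O)Cl
F7 | step 2 | benzyl 15-[(15-chloro-15-oxopentadecanoyl)oxy]pentadecanoate | ClC(=O)CCCCCCCCCCCCCC(=O)OCCCCCCCCCCCCCCC(=O)OCc1ccccc1
F8 | step 2 | 15-{[15-(benzyloxy)-15-oxopentadecyl]oxy}-15-oxopentadecanoic acid | OC(=O)CCCCCCCCCCCCCC(=O)OCCCCCCCCCCCCCCC(=O)OCc1ccccc1
F9 | step 3 | benzyl 15-[(methylsulfonyl)oxy]pentadecanoate | CS(=O)(=O)OCCCCCCCCCCCCCCC(=O)OCc1ccccc1
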